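(The readings were computed from invented constants.)

The target in this flask stands at 34.1% at 2.50 min and at 7.4% at 10.0 min, while the isomer climbs to 86.1%: what is made first leaves again. Both come from starting material and coupling partner by reversible steps, so the late flask should pass from kinetic to thermodynamic control.

- north-west: solid substrate 16 mM; gas 1.3 mM (held); the very flask that is asked about, followed so far
- flask: solid substrate 16 mM; gas 1.3 mM (held); time 50 min

north-west run (percent of the solid substrate charged)

| time / min | solid substrate / % | target / % | isomer of the product / % |
|---|---|---|---|
| 1.33 | 24.8 | 29.0 | 14.8 |
| 2.50 | 0.5 | 34.1 | 36.3 |
| 4.00 | 0.2 | 22.7 | 58.0 |
| 5.00 | 0 | 17.9 | 67.3 |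
| 6.00 | 0 | 14.6 | 74.3 |
| 8.00 | 0 | 10.2 | 81.5 |
| 10.0 | 0 | 7.4 | 86.1 |

(readings scatter by 0.5 percentage points)

- given per volume of solution although it is solid: solid substrate
- at the start none of coupling partner is dissolved
- the analysis behind the earlier runs scatters by 0.5 percentage points, standard deviation
- candidate steps: starting material + coupling partner <-> target; starting material + coupling partner <-> isomer of the product; coupling partner <-> dormant form; gas <-> coupling partner; solid substrate <-> starting material
- at the start none of the solid substrate is in solution
- what has only dissolved of solid substrate counts as not reacted
- the reaction counts as stopped when no species that holds the solid substrate changes by six tenths of a point or more over the second half of the time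

1. which holds at 50 min: what has brought the reaction to rest, or that it has not come to rest (for what has run out or reacted, a solid counts together with what of it has only dissolved) (all of the solid substrate has reacted / forward and back rates have come level / it is still moving)
2. part of the solid substrate that has turned into other species by 50 min (what has only dissolved does not count)
3. amount of target at 50 min, in percent of the solid substrate charged
4. amount of isomer of the product at 50 min, in percent of the solid substrate charged
5. amount of target if the flask were left three thousand times as long, in percent of the solid substrate charged

We solve the two ends and join them. At the late end the isomer rises by 0.0815 min⁻¹ of the charge around a level of 66.1%, but by 0.0230 min⁻¹ around 83.8%, which is slower. If the rise shrinks in proportion to the distance from rest, the line through these two points has slope 0.331 min⁻¹ and reaches zero at isomer 90.7%. The half-time of that approach is 2.09 min, far shorter than the 50 min asked, so we expect rest.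

At the front end, the solid is down to 0% at 5.00 min, so what is neither target nor isomer is dissolved starting material. The readings at 5.00 min and 10.0 min, pooled, give 1.19 of target per starting material. Splitting the remaining 9.30% that way, if this reading of the ratio holds on to rest, gives target 5.03% and conversion 95.7%.

Joined, isomer over target stands at 18.0. We call this the rest ratio, c of isomer over c of target once both steps balance. Both steps share the same starting material and coupling partner, so these cancel from it.

The weak link is the slow point of the line: with the slope held, a scatter of 0.5 percentage points per reading moves rest isomer by about 1.1 points. Reforged, one such shift down or up puts our estimate of the rest ratio at 16.0 or 20.6.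

The forecast, made from the same runs, says forward and back rates have come level, with conversion 95.9%, target 4.9%, isomer 91%, and target 4.9% after the long wait. Its ground is “target is the kinetic product that drains to the isomer”. Our target is a little higher.

The flask gives forward and back rates have come level, with conversion 95.7%, target 5.52%, isomer 90.1%, and target 5.52% after the long wait.

    starting material + coupling partner ⇌ target (K = 980 L mol⁻¹, k = 140 L mol⁻¹ s⁻¹)
    starting material + coupling partner ⇌ isomer of the product (K = 16000 L mol⁻¹, k = 9.40 L mol⁻¹ s⁻¹)
    coupling partner ⇌ dormant form (K = 3.00, k = 0.00920 s⁻¹)
    gas ⇌ coupling partner, rate k4*(csat - [coupling partner]) (kL = 0.280 s⁻¹)
    solid substrate ⇌ starting material, rate k5*(cs5 - [starting material]) while solid is left; crystals form when [starting material] > cs5 (solubility = 7.90 mM, k = 0.0330 s⁻¹)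

The rest ratio of this flask is 16.3, and the balance constant of the isomer step over that of the target step is 16.3; the back turnover of the target step is 99.8% of its forward one. Going down in time, the conversion of this flask has moved by 5 points at 7.06 min, so an asked time near that is what it would take to part from the forecast. The neighbouring flask with 64 mM of solid substrate ends with isomer 90.1% and target 5.52%, a rest ratio of 16.3.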